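The readings were computed with constants of no real substance; noise was put on by code.

**Chain count.** You cannot read a chain length off Tuesday's run. Its readings give monomer in chains, but not the number of chains. So ask first for a ratio of lengths.

the same everywhere: free monomer 0.18 M

| run | protic impurity | initiator | remark | time |
|---|---|---|---|---|
| Tuesday's | 0.027 M | 0.18 mM | run made earlier |  |
| ochre | 0.0180 M | 0.18 mM |  | 5.0 h |
| grey | 0.0180 M | 0.50 mM |  | 5.0 h |

Tuesday's run (percent of the free monomer charged)

| time / min | monomer in chains / % | free monomer / % |
|---|---|---|
| 8.00 | 1.4 | 96.8 |
| 15.0 | 2.3 | 94.1 |
| 30.0 | 3.4 | 87.2 |
| 60.0 | 7.5 | 80.0 |
| 120 | 13.4 | 73.2 |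

(readings scatter by 1 percentage point)

- the average divides the monomer in chains by the number of chains, living and dead together; two radicals that join make one chain
- the earlier runs do not show the number of chains; that part of a forecast is a guess
- no earlier run changes the charge of initiator; that part of a forecast is a guess
- no earlier run changes the charge of protic impurity; that part of a forecast is a guess

* which of the two ends with the longer chains by the average number of monomer units in a chain (living and dead chains, two that joined counted as one) ("neither" if they lie within 10%) (ochre / grey / neither)
* average number of monomer units in a chain (living and dead chains, two that joined counted as one) at the end, ochre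
* average number of monomer units in a chain (living and dead chains, two that joined counted as one) at the end, grey

**The readings.** Take Tuesday's last line. The monomer neither free nor in chains is 13.4% of the charge, near the 15.0% that the protic impurity's charge amounts to. So read the impurity as taking monomer without making chains. Ochre and grey carry the same impurity charge, so set it aside for the ratio.

**Length factor.** Let I be the initiator charge. Radicals form in proportion to I and vanish in pairs, so their steady-state level goes as the root of I. Growth follows that level, while the number of chains follows I. At equal free monomer, then, the average length goes as one over the root of I. For grey against ochre, F = 0.600. This length factor F is the root of the old initiator charge over the new one, and it multiplies the average length at equal free monomer. F falls short of one by more than the margin of 10%, so call ochre longer. Commit to the ratio, not to a length, since the chain count is a guess.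

**Your forecast.** It says ochre, with 1600 for ochre (range 350 to 6000) and 850 for grey (range 180 to 3200): “Ochre is longer, since the grey/ochre ratio is about 0.53”.

**The flasks.** Ochre ends at 319 units per chain and grey at 174, so ochre is longer. Both lie below your ranges, and your lengths are high by factors of 5.02 and 4.89.

    initiator → 2 initiating radical (k = 0.290 h⁻¹)
    free monomer + initiating radical → growing radical + monomer in chains (k = 5.30 × 10⁵ L mol⁻¹ s⁻¹)
    free monomer + growing radical → monomer in chains + growing radical, rate k3*[growing radical]*[free monomer] (k = 2.60 × 10⁷ L mol⁻¹ h⁻¹)
    2 growing radical → dead chain (k = 1.30 × 10⁹ L mol⁻¹ s⁻¹)
    protic impurity + free monomer → quenched substrate (k = 9.70 L mol⁻¹ h⁻¹)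

**One comparison.** The flask ratio is 0.545, against F of 0.600. The gap between the flasks comes from the difference in initiator: give grey ochre's charge, and its length moves from 174 to 319.

**Second flask.** Take a neighbour like grey, but with 1.3 × 10⁻⁴ M of initiator. Against ochre, F is 1.18, which gives 376 units per chain. The flask gives 384.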